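**Strategy**

The cycloheptadiene (ring C) is joined to the bicyclo[3.3.1]nonane only through its ring-fusion pair, the methyl-bearing quaternary carbon and the adjacent CH. The route forms the two ring C bonds to this pair, from the ring CH2 and from the methyl-bearing diene carbon, in one keteniminium–alkene [2+2] cycloaddition: an auxiliary-bearing keteniminium ion that already carries the δ-lactone (ring D) as a cyclic iodoalkene adds to an (E)-trisubstituted alkene diester. The step unites both halves, translates alkene geometry into the trans ring fusion and stores strain; a radical three-carbon ring expansion of the cyclobutanone then inserts the lactone alkene to give ring C.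

Key step: step 11

**Remarks on the chemistry (assumptions)**

- The enantiomer of the auxiliary whose shielding of one keteniminium face leads to the ring configuration drawn for 21 and 22 is used in step 6.
- The CH(CH3)CO2Me centre created in step 8 is racemic and is carried as an epimer mixture (drawn without configuration in 17–25 and 27); it is enolised and re-formed under substrate control in step 15.
- The ring carbon α to the ketone in 21 and 22 is drawn as the isomer with its side chain trans to the acetate arm; its configuration is inconsequential because it becomes CH2 in step 12.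

**Lactone fragment (steps 1–6)**

Step 1
Reactants: 1 2-methyl-4-(trimethylsilyl)but-3-yn-2-ol; 2 allylmagnesium bromide; 3 oxirane
Product: 5 (3E)-5-methyl-4-(prop-2-en-1-yl)-3-(trimethylsilyl)hex-3-ene-1,5-diol, via alkenylmagnesium chelate 4 (not isolated)
Conditions: 2 (2.5 equiv), Et2O, reflux; then CuI (cat.), 3, THF, −30 °C to rt; aq. NH4Cl
Reagents that add atoms: none
Why: Alkoxide-directed anti-carbomagnesiation puts the allyl group on the alkyne carbon next to the carbinol and magnesium on the silyl-bearing carbon in a five-membered chelate, so copper-catalysed opening of oxirane with retention places the hydroxyethyl arm cis to the carbinol carbon (tandem carbomagnesiation–epoxide alkylation).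

Step 2
Reactants: 5 the diol
Product: 6 6,6-dimethyl-5-(prop-2-en-1-yl)-4-(trimethylsilyl)-3,6-dihydro-2H-pyran-2-one
Conditions: TEMPO (cat.), PhI(OAc)2, CH2Cl2, rt
Reagents that add atoms: none
Why: Oxoammonium oxidation of the primary alcohol, then of the lactol it forms with the cis tertiary hydroxyl, should give the δ-lactone (oxidative lactonisation); the tertiary alcohol, vinylsilane and allyl group are inert.

Step 3
Reactants: 6 the silyl lactone
Product: 7 4-iodo-6,6-dimethyl-5-(prop-2-en-1-yl)-3,6-dihydro-2H-pyran-2-one
Conditions: N-iodosuccinimide, (CF3)2CHOH, 0 °C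
Reagents that add atoms: N-iodosuccinimide, O=C1CCC(=O)N1I
Why: Electrophilic ipso-iododesilylation through the β-silyl cation replaces silicon by iodine on the same carbon and should be faster than any reaction at the monosubstituted allyl alkene.

Step 4
Reactants: 7 the iodo lactone
Product: 9 5-(3-hydroxypropyl)-4-iodo-6,6-dimethyl-3,6-dihydro-2H-pyran-2-one, via B-alkyl-9-borabicyclononane 8 (not isolated)
Conditions: 9-BBN, THF, 0 °C to rt; then H2O2, aq. NaOAc
Reagents that add atoms: hydrogen peroxide, OO; 9-borabicyclo[3.3.1]nonane, B1C2CCCC1CCC2 (boryl group of 8 only)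
Why: Anti-Markovnikov hydroboration–oxidation; the bulky borane selects the terminal alkene over the tetrasubstituted iodoalkene and does not reduce the lactone.

Step 5
Reactants: 9 the primary alcohol
Product: 10 3-(4-iodo-2,2-dimethyl-6-oxo-5,6-dihydro-2H-pyran-3-yl)propanoic acid
Conditions: TEMPO (cat.), PhI(OAc)2, MeCN–H2O, rt
Reagents that add atoms: water, O
Why: Oxoammonium oxidation of the primary alcohol through the aldehyde hydrate should give the carboxylic acid without touching the lactone or the iodoalkene.

Step 6
Reactants: 10 the acid; 11 trans-2,5-dimethylpyrrolidine (the enantiomer that gives the drawn configuration of 22)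
Product: 13 5-[3-(trans-2,5-dimethylpyrrolidin-1-yl)-3-oxopropyl]-4-iodo-6,6-dimethyl-3,6-dihydro-2H-pyran-2-one, via acid chloride 12 (not isolated)
Conditions: (COCl)2, DMF (cat.), CH2Cl2, 0 °C; then 11, Et3N, 0 °C to rt
Reagents that add atoms: oxalyl chloride, O=C(Cl)C(=O)Cl (chlorine of 12 only)
Why: Acylation of the hindered C2-symmetric secondary amine through the acid chloride (amide formation) installs the chiral auxiliary.

**Alkene fragment (steps 7–10)**

Step 7
Reactants: 14 2-methyl-2-vinyloxirane; 15 dimethyl 2-methylpropanedioate
Product: 16 dimethyl 2-[(2E)-4-hydroxy-3-methylbut-2-en-1-yl]-2-methylpropanedioate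
Conditions: Pd(PPh3)4 (cat.), THF, rt
Reagents that add atoms: none
Why: Zerovalent palladium opens the vinyl epoxide to a π-allyl alkoxide that deprotonates the malonate, and attack at the distal terminus should give the 1,4-adduct as the E allylic alcohol (Tsuji–Trost allylation under neutral conditions).

Step 8
Reactants: 16 the malonate
Product: 17 methyl (4E)-6-hydroxy-2,5-dimethylhex-4-enoate
Conditions: LiCl, H2O, DMSO, 150 °C
Reagents that add atoms: none
Why: Krapcho dealkoxycarbonylation removes one of the geminal esters; the new CH(CH3) centre is racemic, which is of no consequence.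

Step 9
Reactants: 17 the allylic alcohol
Product: 18 methyl (4E)-6-[(methoxycarbonyl)oxy]-2,5-dimethylhex-4-enoate
Conditions: ClCO2Me, pyridine, CH2Cl2, 0 °C
Reagents that add atoms: methyl chloroformate, COC(=O)Cl
Why: O-acylation of the primary allylic alcohol gives the allylic carbonate needed for ionisation.

Step 10
Reactants: 18 the allylic carbonate
Product: 19 dimethyl (4E)-2,5-dimethylhept-4-enedioate
Conditions: Pd(OAc)2 (cat.), PPh3, CO (20 bar), toluene, 50 °C
Reagents that add atoms: carbon monoxide, [C-]#[O+]
Why: Decarboxylative palladium-catalysed carbonylation (oxidative addition, CO insertion at the primary allyl terminus, capture by the released methoxide) should give the β,γ-unsaturated ester with the E geometry retained.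

**Union and completion (steps 11–20)**

Step 11
Reactants: 13 the pyrrolidine amide; 19 the (E)-alkene diester
Product: 22 cyclobutanone bearing the lactone-methyl arm at C-2; CH3 plus CH2CO2Me at C-3; the CH2CH(CH3)CO2Me arm at C-4, via keteniminium triflate 20 (not isolated), via cyclobutaniminium triflate 21 (not isolated)
Conditions: Tf2O, 2,4,6-collidine, ClCH2CH2Cl, −20 to 70 °C; then aq. NaHCO3, rt
Reagents that add atoms: water, O (ketone oxygen of 22); triflic anhydride, O=S(=O)(OS(=O)(=O)C(F)(F)F)C(F)(F)F (counter-ion of 20 and 21 only)
Why: Tf2O activates the amide oxygen and collidine removes an α-proton to give keteniminium ion 20; the CH end of alkene 19 attacks its central carbon while the developing tertiary cationic centre closes onto the terminal carbon, and water then hydrolyses iminium salt 21 and releases the auxiliary. The closest known reaction type is the keteniminium–alkene [2+2] cycloaddition to cyclobutanones, including its auxiliary-controlled form with C2-symmetric pyrrolidine amides. The four-membered ring is closed by an asynchronous thermal [2+2] cycloaddition in which both new bonds form on the same face of the alkene. The quaternary C(CH3) centre and the neighbouring CH centre keep the E geometry of 19, so the ring methyl is cis to the CH2CH(CH3)CO2Me arm (the later trans ring fusion), and their absolute sense is set by the pyrrolidine, which blocks one face of the keteniminium C=C; the third ring centre, α to the ketone, is erased in step 12. The step needs regioselectivity (carbonyl carbon to the CH end), secured by the tertiary cation-like transition state, and chemoselectivity for the amide over the esters and lactone, secured by its far more basic oxygen; the tetrasubstituted iodoalkene is too hindered and electron-poor to compete with 19.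

Step 12
Reactants: 22 the cyclobutanone
Product: 23 ring-expanded enone (seven-membered ring C fused to lactone ring D through a tetrasubstituted C=C conjugated to the new ketone)
Conditions: Bu3SnH (slow addition), AIBN (cat.), benzene, 80 °C
Reagents that add atoms: none
Why: Dowd–Beckwith-type three-carbon ring expansion: the alkenyl radical from the iodide, held cis to the tether, adds to the strained cyclobutanone carbonyl (five-membered closure), β-scission of the fused bond of the alkoxy radical opens the four-membered ring to the cycloheptenone, and the resulting secondary radical takes hydrogen from the stannane to become the ring CH2.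

Step 13
Reactants: 23 the enone
Product: 24 dienyl triflate (triflate on the former ketone carbon; both C=C exocyclic to ring D)
Conditions: Tf2O, 2,6-di-tert-butyl-4-methylpyridine, CH2Cl2, 0 °C to rt; aq. NaHCO3
Reagents that add atoms: triflic anhydride, O=S(=O)(OS(=O)(=O)C(F)(F)F)C(F)(F)F
Why: O-triflation of the enone and loss of a γ-proton from the ring CH2 should give the through-conjugated dienyl triflate (as with steroidal 4-en-3-ones); the only γ-hydrogens are on that CH2 and the α′ methine next to the quaternary carbon is hindered.

Step 14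
Reactants: 24 the dienyl triflate diester
Product: 25 tricyclic β-keto ester (cyclohexanone trans-fused to ring C)
Conditions: LiN(SiMe3)2 (3.3 equiv), THF, −78 to 0 °C; aq. NH4Cl
Reagents that add atoms: none
Why: Dieckmann condensation: the acetate enolate attacks the propanoate ester to close the six-membered ring, the only mode that gives an enolisable β-keto ester; the lactone enolate that forms first lies trans across the exocyclic C=C and cannot reach either ester.

Step 15
Reactants: 25 the β-keto ester; 26 2-methylprop-2-enal
Product: 28 bicyclo[3.3.1]nonane ketol, via Michael adduct 27 (not isolated)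
Conditions: 1,1,3,3-tetramethylguanidine (cat.), CH2Cl2, 0 °C to rt
Reagents that add atoms: none
Why: Michael–aldol annulation: the β-keto ester enolate adds to the enal axially on the face opposite the axial angular methyl group, and the tethered aldehyde can then reach only the same face of the methyl-bearing α′-carbon, so the aldol closure sets both bridgeheads; the CH(CH3) and CH(OH) centres of the new bridge are left as mixtures that later steps erase.

Step 16
Reactants: 28 the ketol
Product: 29 exocyclic-methylene alcohol (bridging ketone converted to C=CH2)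
Conditions: Zn, CH2Br2, TiCl4, THF–CH2Cl2, 0 °C to rt
Reagents that add atoms: dibromomethane, BrCBr
Why: Takai–Lombardo methylenation: the non-basic geminal dimetallic reagent should methylenate the hindered, non-enolisable bridging ketone without touching the esters, lactone, free hydroxyl or triflate, and it excludes retro-aldol cleavage.

Step 17
Reactants: 29 the secondary alcohol
Product: 30 bridge ketone
Conditions: Dess–Martin periodinane, pyridine, CH2Cl2, rt
Reagents that add atoms: none
Why: Dess–Martin oxidation of the hindered secondary alcohol to the ketone under neutral conditions.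

Step 18
Reactants: 30 the ketone
Product: 33 tertiary α-hydroxy ketone, via silyl enol ether 31 (not isolated), via α-silyloxy ketone 32 (not isolated)
Conditions: Me3SiOTf, Et3N, CH2Cl2, 0 °C; then dimethyldioxirane, acetone, −78 °C; then aq. citric acid, MeOH
Reagents that add atoms: dimethyldioxirane, CC1(C)OO1; trimethylsilyl triflate, C[Si](C)(C)OS(=O)(=O)C(F)(F)F (silyl group of 31 and 32 only)
Why: Rubottom oxidation: soft enolisation affects only the ketone, which can enolise only toward the CH(CH3) carbon, and the dioxirane should epoxidise the electron-rich silyl enol ether on the exo face (away from the other three-carbon bridge) faster than the exocyclic methylene or the electron-poor dienyl triflate, giving the exo hydroxyl after silyl migration and hydrolysis.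

Step 19
Reactants: 33 the α-hydroxy ketone
Product: 34 spiro-epoxide dienyl triflate
Conditions: VO(acac)2 (cat.), t-BuOOH, CH2Cl2, 0 °C to rt
Reagents that add atoms: tert-butyl hydroperoxide, CC(C)(C)OO
Why: Vanadium-catalysed hydroxyl-directed epoxidation: the tertiary hydroxyl, which can sit over the exocyclic alkene when its ring is a boat, should deliver oxygen to the methylene face on the side of the ketone-bearing bridge, which is also the face remote from the axial angular methyl group; the dienyl triflate has no directing group.

Step 20
Reactants: 34 the epoxide triflate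
Product: 35 target CNP0605450.1
Conditions: Me4Sn, Pd2(dba)3 (cat.), AsPh3, N-methylpyrrolidone, 50 °C; aq. KF
Reagents that add atoms: tetramethylstannane, C[Sn](C)(C)C
Why: Stille coupling (oxidative addition of the dienyl triflate, methyl transfer from tin, reductive elimination) should install the methyl group of the tetrasubstituted diene under neutral conditions that leave the epoxide, ketol, ester and lactone untouched.

**Compound list**

1 | 2-methyl-4-(trimethylsilyl)but-3-yn-2-ol | CC(C)(O)C#C[Si](C)(C)C | starting material
2 | allylmagnesium bromide | C=CC[Mg]Br | starting material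
3 | oxirane | C1CO1 | starting material
4 | 5,5-dimethyl-4-(prop-2-en-1-yl)-3-(trimethylsilyl)-2,5-dihydro-1,2-oxamagnesole (alkenylmagnesium alkoxide chelate) | CC1(C)O[Mg]C([Si](C)(C)C)=C1CC=C | intermediate
5 | (3E)-5-methyl-4-(prop-2-en-1-yl)-3-(trimethylsilyl)hex-3-ene-1,5-diol (hydroxyethyl arm cis to the carbinol carbon) | CC(C)(O)/C(CC=C)=C(\CCO)[Si](C)(C)C | intermediate
6 | 6,6-dimethyl-5-(prop-2-en-1-yl)-4-(trimethylsilyl)-3,6-dihydro-2H-pyran-2-one | CC1(C)OC(=O)CC([Si](C)(C)C)=C1CC=C | intermediate
7 | 4-iodo-6,6-dimethyl-5-(prop-2-en-1-yl)-3,6-dihydro-2H-pyran-2-one | CC1(C)OC(=O)CC(I)=C1CC=C | intermediate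
8 | 9-[3-(4-iodo-2,2-dimethyl-6-oxo-5,6-dihydro-2H-pyran-3-yl)propyl]-9-borabicyclo[3.3.1]nonane | CC1(C)OC(=O)CC(I)=C1CCCB1C2CCCC1CCC2 | intermediate
9 | 5-(3-hydroxypropyl)-4-iodo-6,6-dimethyl-3,6-dihydro-2H-pyran-2-one | CC1(C)OC(=O)CC(I)=C1CCCO | intermediate
10 | 3-(4-iodo-2,2-dimethyl-6-oxo-5,6-dihydro-2H-pyran-3-yl)propanoic acid | CC1(C)OC(=O)CC(I)=C1CCC(=O)O | intermediate
11 | trans-2,5-dimethylpyrrolidine (one enantiomer; drawn without its configuration here and in 13, 20 and 21) | CC1CCC(C)N1 | starting material
12 | 3-(4-iodo-2,2-dimethyl-6-oxo-5,6-dihydro-2H-pyran-3-yl)propanoyl chloride | CC1(C)OC(=O)CC(I)=C1CCC(=O)Cl | intermediate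
13 | 5-[3-(trans-2,5-dimethylpyrrolidin-1-yl)-3-oxopropyl]-4-iodo-6,6-dimethyl-3,6-dihydro-2H-pyran-2-one | CC1CCC(C)N1C(=O)CCC1=C(I)CC(=O)OC1(C)C | intermediate
14 | 2-methyl-2-vinyloxirane (racemic) | CC1(C=C)CO1 | starting material
15 | dimethyl 2-methylpropanedioate | COC(=O)C(C)C(=O)OC | starting material
16 | dimethyl 2-[(2E)-4-hydroxy-3-methylbut-2-en-1-yl]-2-methylpropanedioate | COC(=O)C(C)(C/C=C(\C)CO)C(=O)OC | intermediate
17 | methyl (4E)-6-hydroxy-2,5-dimethylhex-4-enoate (racemic) | COC(=O)C(C)C/C=C(\C)CO | intermediate
18 | methyl (4E)-6-[(methoxycarbonyl)oxy]-2,5-dimethylhex-4-enoate | COC(=O)C(C)C/C=C(\C)COC(=O)OC | intermediate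
19 | dimethyl (4E)-2,5-dimethylhept-4-enedioate (racemic at C-2) | COC(=O)C(C)C/C=C(\C)CC(=O)OC | intermediate
20 | keteniminium triflate from 13: N-alkenylidene-trans-2,5-dimethylpyrrolidinium triflate carrying the iodo lactone | CC1CCC(C)[N+]1=C=CCC1=C(I)CC(=O)OC1(C)C.[O-]S(=O)(=O)C(F)(F)F | intermediate
21 | cyclobutaniminium triflate: [2+2] adduct of 20 and 19; ring methyl cis to both ring side arms | COC(=O)C(C)C[C@H]1C(=[N+]2C(C)CCC2C)[C@@H](CC2=C(I)CC(=O)OC2(C)C)[C@@]1(CC(=O)OC)C.[O-]S(=O)(=O)C(F)(F)F | intermediate
22 | cyclobutanone: 2-[(4-iodo-2,2-dimethyl-6-oxo-5,6-dihydro-2H-pyran-3-yl)methyl]-3-(2-methoxy-2-oxoethyl)-4-(3-methoxy-2-methyl-3-oxopropyl)-3-methylcyclobutan-1-one; ring methyl cis to the C-2 and C-4 arms; absolute configuration as in the SMILES | COC(=O)C(C)C[C@H]1C(=O)[C@@H](CC2=C(I)CC(=O)OC2(C)C)[C@@]1(CC(=O)OC)C | intermediate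
23 | ring-expanded enone: cycloheptenone (ring C) fused to the δ-lactone (ring D) through a tetrasubstituted C=C; quaternary C(CH3)(CH2CO2Me) next to CH(CH2CH(CH3)CO2Me), which is α to the ketone | COC(=O)C(C)C[C@H]1C(=O)C2=C(CC[C@@]1(CC(=O)OC)C)C(C)(C)OC(=O)C2 | intermediate
24 | dienyl triflate of 23: C(OTf)=C and C=CH double bonds both exocyclic to ring D | COC(=O)C(C)C[C@H]1C(OS(=O)(=O)C(F)(F)F)=C2CC(=O)OC(C)(C)C2=CC[C@@]1(CC(=O)OC)C | intermediate
25 | tricyclic β-keto ester: 2-methoxycarbonyl-6-methylcyclohexanone trans-fused to ring C at the C(CH3)/CH pair | COC(=O)C1C(=O)C(C)C[C@H]2C(OS(=O)(=O)C(F)(F)F)=C3CC(=O)OC(C)(C)C3=CC[C@@]21C | intermediate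
26 | 2-methylprop-2-enal | CC(=C)C=O | starting material
27 | Michael adduct: quaternary C(CO2Me) carrying the CH2CH(CH3)CHO chain trans to the angular methyl group | COC(=O)[C@@]1(CC(C)C=O)C(=O)C(C)C[C@H]2C(OS(=O)(=O)C(F)(F)F)=C3CC(=O)OC(C)(C)C3=CC[C@@]21C | intermediate
28 | bicyclo[3.3.1]nonane ketol: bridgeheads C(CO2Me) and C(CH3); bridging ketone; CH2–CH(CH3)–CH(OH) bridge (epimers) | COC(=O)[C@]12CC(C)C(O)[C@](C)(C[C@H]3C(OS(=O)(=O)C(F)(F)F)=C4CC(=O)OC(C)(C)C4=CC[C@@]31C)C2=O | intermediate
29 | exocyclic-methylene alcohol: as 28 with C=CH2 in place of the bridging ketone | COC(=O)[C@]12CC(C)C(O)[C@](C)(C[C@H]3C(OS(=O)(=O)C(F)(F)F)=C4CC(=O)OC(C)(C)C4=CC[C@@]31C)C2=C | intermediate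
30 | bridge ketone: as 29 with the CH(OH) oxidised to C=O | COC(=O)[C@]12CC(C)C(=O)[C@](C)(C[C@H]3C(OS(=O)(=O)C(F)(F)F)=C4CC(=O)OC(C)(C)C4=CC[C@@]31C)C2=C | intermediate
31 | trimethylsilyl enol ether of 30 (C(CH3)=C(OSiMe3) in the bridge) | COC(=O)[C@]12CC(C)=C(O[Si](C)(C)C)[C@](C)(C[C@H]3C(OS(=O)(=O)C(F)(F)F)=C4CC(=O)OC(C)(C)C4=CC[C@@]31C)C2=C | intermediate
32 | α-trimethylsilyloxy ketone (silyloxy group exo) | COC(=O)[C@]12C[C@@](C)(O[Si](C)(C)C)C(=O)[C@](C)(C[C@H]3C(OS(=O)(=O)C(F)(F)F)=C4CC(=O)OC(C)(C)C4=CC[C@@]31C)C2=C | intermediate
33 | tertiary α-hydroxy ketone (hydroxyl exo; methyl toward the other bridge) | COC(=O)[C@]12C[C@@](C)(O)C(=O)[C@](C)(C[C@H]3C(OS(=O)(=O)C(F)(F)F)=C4CC(=O)OC(C)(C)C4=CC[C@@]31C)C2=C | intermediate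
34 | spiro-epoxide dienyl triflate (epoxide oxygen on the side of the ketone-bearing bridge) | COC(=O)[C@]12C[C@@](C)(O)C(=O)[C@](C)(C[C@H]3C(OS(=O)(=O)C(F)(F)F)=C4CC(=O)OC(C)(C)C4=CC[C@@]31C)[C@]21CO1 | intermediate
35 | CNP0605450.1: spiro-epoxy bicyclo[3.3.1]nonane methyl ester trans-fused to the lactone-annulated cycloheptadiene | COC(=O)[C@]12C[C@@](C)(O)C(=O)[C@](C)(C[C@H]3C(C)=C4CC(=O)OC(C)(C)C4=CC[C@@]31C)[C@]21CO1 | target

**Step count and risks**

Total step count: 20. Longest linear sequence: 16 steps (steps 1–6, then 11–20).

Steps most likely to fail: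

1. Step 12. The alkenyl radical may be reduced by the stannane before it adds to the carbonyl group, or the alkoxy radical may cleave the non-fused cyclobutane bond. The fallback sets out from 22. An intramolecular Nozaki–Hiyama–Kishi addition (CrCl2, NiCl2 cat., DMF) of the iodoalkene to the cyclobutanone would give the tricyclic tertiary cyclobutanol F1. Hypoiodite fragmentation (PhI(OAc)2, I2, visible light) then generates the alkoxy radical with no hydride donor present and should give, by β-scission of the fused bond and iodine capture, the ring-expanded secondary iodide F2. Bu3SnH and AIBN remove the iodine, and the route is rejoined at 23.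

2. Step 11. The auxiliary may discriminate poorly between the two faces, so that both ring configurations form. The fallback sets out from acid chloride 12, which with dimethylamine gives the N,N-dimethylamide F3. Under the same activation this forms the achiral keteniminium triflate F4, which with 19 gives the racemic cyclobutaniminium triflate F5 and, after hydrolysis, 22 together with its mirror-image ring isomer F6. The two are separated by preparative chromatography on a chiral stationary phase, and the route is rejoined at 22.

3. Step 1. The hindered α-silyl alkenylmagnesium chelate may fail to open oxirane and simply be protonated on work-up. The fallback sets out from chelate 4, which is quenched with iodine to give the iodoalkene F7. Negishi coupling with [2-(tert-butyldimethylsilyloxy)ethyl]zinc iodide (Pd(P(t-Bu)3)2, THF) would give the silyl ether F8, and Bu4NF frees the primary alcohol, so the route is rejoined at 5.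

Further compounds
F1 | step 12 | tricyclic cyclobutanol from carbonyl addition of the alkenyl unit of 22 (cyclopentene cis-fused to the cyclobutane; tertiary hydroxyl at the fusion carbon) | COC(=O)C(C)C[C@H]1[C@@]2(O)C3=C(C[C@H]2[C@@]1(CC(=O)OC)C)C(C)(C)OC(=O)C3
F2 | step 12 | ring-expanded enone carrying iodine on the ring carbon next to the quaternary centre (epimers) | COC(=O)C(C)C[C@H]1C(=O)C2=C(CC(I)[C@@]1(CC(=O)OC)C)C(C)(C)OC(=O)C2
F3 | step 11 | 3-(4-iodo-2,2-dimethyl-6-oxo-5,6-dihydro-2H-pyran-3-yl)-N,N-dimethylpropanamide | CN(C)C(=O)CCC1=C(I)CC(=O)OC1(C)C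
F4 | step 11 | N,N-dimethylketeniminium triflate from F3 | C[N+](C)=C=CCC1=C(I)CC(=O)OC1(C)C.[O-]S(=O)(=O)C(F)(F)F
F5 | step 11 | N,N-dimethylcyclobutaniminium triflate, racemic (enantiomer leading to 22 shown) | COC(=O)C(C)C[C@H]1C(=[N+](C)C)[C@@H](CC2=C(I)CC(=O)OC2(C)C)[C@@]1(CC(=O)OC)C.[O-]S(=O)(=O)C(F)(F)F
F6 | step 11 | mirror-image ring isomer of cyclobutanone 22 | COC(=O)C(C)C[C@@H]1C(=O)[C@H](CC2=C(I)CC(=O)OC2(C)C)[C@]1(CC(=O)OC)C
F7 | step 1 | 4-iodo-2-methyl-3-(prop-2-en-1-yl)-4-(trimethylsilyl)but-3-en-2-ol (iodine cis to the carbinol carbon) | CC(C)(O)/C(CC=C)=C(\I)[Si](C)(C)C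
F8 | step 1 | primary tert-butyldimethylsilyl ether of diol 5 | CC(C)(O)/C(CC=C)=C(\CCO[Si](C)(C)C(C)(C)C)[Si](C)(C)C
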